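## Plan

Rings: A = guaiacyl ketone ring; B = aryl on furofuran C2; C = benzo ring of the dihydrobenzofuran on furofuran C6; D = its 2-aryl group. The furofuran is numbered as 3,7-dioxabicyclo[3.3.0]octane.
Retrosynthesis cuts (a) the bond from the ketone α-carbon to ring B, (b) the ether bonds O3–C2 and O7–C6, leaving a 1,4-diaryl-2,3-bis(hydroxymethyl)butane-1,4-diol, and (c) C1–C2 and C5–C6 in one operation.
Enabling feature: the bridgeheads C1 and C5 are neighbours, each flanked by one CH2O carbon (C8, C4) and one aryl-bearing carbon (C2, C6). This is Cα/Cβ of a 5-alkoxybutenolide whose carbonyl and acetal carbons become C8 and C4, so C6 (ring C) can arrive as a lithiated dithiane and C2 (ring B) as an aldehyde.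
Forward: rings D and C are joined as a benzyl aryl ether and the dihydrofuran ring closes by Rh carbenoid C–H insertion. The three-component union builds the C2–C1–C5–C6 chain; dithiane hydrolysis and reduction follow, then both tetrahydrofuran rings close. Ring A with its keto arm is attached last by Negishi coupling, then all silyl groups are removed.
Stereochemistry: dihydrobenzofuran C2/C3 (cis) from the chiral Rh carboxylate; furofuran C5 from the (5R)-menthyloxy acetal, C1 trans to it, C2 and C6 by exo capture of benzylic cations; the ketone α-carbon from the chiral Ni/pybox catalyst.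

Key step: step 11

Assumption: for Rh2(R-PTTL)4 (step 6) and for the pybox ligand (step 19) the antipode that delivers the drawn configuration is the one used; the sense of induction is to be settled on a model substrate.

Abbreviations: TBS = tert-butyldimethylsilyl, TBSO = its ether; TMS = trimethylsilyl; TES = triethylsilyl; l-menthyl = (1R,2S,5R)-menthyl. ArC = (2S,3S)-cis-2-[4-(TBSO)-3-methoxyphenyl]-3-(TBSO-methyl)-7-methoxy-2,3-dihydrobenzofuran-5-yl. ArB = 4-(TBSO)-3-iodo-5-methoxyphenyl.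

## Route

Step 1
Reactants: 1 vanillin
Product: 2 4-(TBSO)-3-methoxybenzaldehyde
Conditions: TBSCl, imidazole, DMF, rt
Reagents that add atoms: tert-butyldimethylsilyl chloride, CC(C)(C)[Si](C)(C)Cl
Why: Imidazole-promoted O-silylation of the phenol, a standard silyl ether protection that should hold through the hydride, Mitsunobu, carbenoid and organolithium steps and fall to fluoride at the end.

Step 2
Reactants: 2 4-(TBSO)-3-methoxybenzaldehyde
Product: 3 [4-(TBSO)-3-methoxyphenyl]methanol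
Conditions: NaBH4, MeOH/THF, 0 °C
Reagents that add atoms: none
Why: Borohydride reduction of the aldehyde to the benzylic alcohol, fast enough at 0 °C to leave the aryl silyl ether untouched.

Step 3
Reactants: 3 [4-(TBSO)-3-methoxyphenyl]methanol; 4 5-iodovanillin (4-hydroxy-3-iodo-5-methoxybenzaldehyde)
Product: 5 4-{[4-(TBSO)-3-methoxybenzyl]oxy}-3-iodo-5-methoxybenzaldehyde
Conditions: PPh3, DIAD, THF, 0 °C to rt
Reagents that add atoms: none
Why: Mitsunobu etherification, in which the phenol of 4 (made acidic by the para formyl group) is alkylated by the activated primary benzylic alcohol under neutral conditions that spare the silyl ether and the aldehyde.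

Step 4
Reactants: 5 4-{[4-(TBSO)-3-methoxybenzyl]oxy}-3-iodo-5-methoxybenzaldehyde
Product: 6 2-(4-{[4-(TBSO)-3-methoxybenzyl]oxy}-3-iodo-5-methoxyphenyl)-1,3-dioxolane
Conditions: (TMSOCH2)2, TMSOTf (cat.), CH2Cl2, −78 °C
Reagents that add atoms: 1,2-bis(trimethylsilyloxy)ethane, C[Si](C)(C)OCCO[Si](C)(C)C
Why: Silyl-transfer acetalisation (TMSOTf-catalysed dioxolane formation) masks the aldehyde at −78 °C without cleaving the acid-labile benzyl aryl ether, so that it survives the diazo, carbenoid and hydride steps.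

Step 5
Reactants: 6 2-(4-{[4-(TBSO)-3-methoxybenzyl]oxy}-3-iodo-5-methoxyphenyl)-1,3-dioxolane
Product: 7 ethyl 2-diazo-2-[2-{[4-(TBSO)-3-methoxybenzyl]oxy}-5-(1,3-dioxolan-2-yl)-3-methoxyphenyl]acetate
Conditions: N2CHCO2Et, Pd(PPh3)4 (cat.), Ag2CO3, Et3N, toluene, rt
Reagents that add atoms: ethyl diazoacetate, CCOC(=O)C=[N+]=[N-]
Why: Palladium-catalysed cross-coupling of an aryl iodide with ethyl diazoacetate (oxidative addition to zerovalent palladium, silver-assisted transfer of the diazoacetate carbon, reductive elimination with the diazo group kept) gives the donor/acceptor diazo ester directly.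

Step 6
Reactants: 7 ethyl 2-diazo-2-[2-{[4-(TBSO)-3-methoxybenzyl]oxy}-5-(1,3-dioxolan-2-yl)-3-methoxyphenyl]acetate
Product: 8 ethyl (2S,3R)-cis-2-[4-(TBSO)-3-methoxyphenyl]-5-(1,3-dioxolan-2-yl)-7-methoxy-2,3-dihydrobenzofuran-3-carboxylate
Conditions: Rh2(R-PTTL)4 (dirhodium tetrakis[N-phthaloyl-(R)-tert-leucinate], cat.), toluene, −78 °C
Reagents that add atoms: none
Why: Intramolecular 1,5 C–H insertion of the rhodium donor/acceptor carbenoid into the electron-rich benzylic ether C–H bond closes the dihydrofuran ring, the chiral carboxylate ligands setting C2 and C3 together and the concerted insertion giving the cis ester as the kinetic product.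

Step 7
Reactants: 8 ethyl (2S,3R)-cis-2-[4-(TBSO)-3-methoxyphenyl]-5-(1,3-dioxolan-2-yl)-7-methoxy-2,3-dihydrobenzofuran-3-carboxylate
Product: 9 {(2S,3S)-cis-2-[4-(TBSO)-3-methoxyphenyl]-5-(1,3-dioxolan-2-yl)-7-methoxy-2,3-dihydrobenzofuran-3-yl}methanol
Conditions: i-Bu2AlH (DIBAL-H), CH2Cl2, −78 to −20 °C; aq. KNaC4H4O6 work-up
Reagents that add atoms: none
Why: Ester reduction with an aluminium hydride at low temperature is non-basic, so C3 (α to the ester) should not epimerise to the trans series before it becomes a configurationally stable CH2OH-bearing carbon.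

Step 8
Reactants: 9 {(2S,3S)-cis-2-[4-(TBSO)-3-methoxyphenyl]-5-(1,3-dioxolan-2-yl)-7-methoxy-2,3-dihydrobenzofuran-3-yl}methanol
Product: 10 2-ArC-1,3-dioxolane
Conditions: TBSCl, imidazole, DMF, rt
Reagents that add atoms: tert-butyldimethylsilyl chloride, CC(C)(C)[Si](C)(C)Cl
Why: O-silylation of the primary alcohol removes the last acidic proton before the organolithium chemistry.

Step 9
Reactants: 10 2-ArC-1,3-dioxolane
Product: 11 2-ArC-1,3-dithiane
Conditions: HS(CH2)3SH, MgBr2·OEt2, Et2O, rt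
Reagents that add atoms: propane-1,3-dithiol, SCCCS
Why: Lewis acid-mediated transthioacetalisation turns the dioxolane into the dithiane, MgBr2·OEt2 being mild enough for both silyl ethers and for the benzylic aryl ether at C2 of the dihydrobenzofuran.

Step 10
Reactants: 4 5-iodovanillin
Product: 12 4-(TBSO)-3-iodo-5-methoxybenzaldehyde
Conditions: TBSCl, imidazole, DMF, rt
Reagents that add atoms: tert-butyldimethylsilyl chloride, CC(C)(C)[Si](C)(C)Cl
Why: O-silylation of the phenol gives a non-enolisable, base-stable aldehyde whose iodine is a spectator until the zinc insertion of step 19.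

Step 11
Reactants: 11 2-ArC-1,3-dithiane; 13 (5R)-5-(l-menthyloxy)-2(5H)-furanone; 12 4-(TBSO)-3-iodo-5-methoxybenzaldehyde
Product: 16 (3S,4R,5R)-3-[ArB(hydroxy)methyl]-4-(2-ArC-1,3-dithian-2-yl)-5-(l-menthyloxy)dihydrofuran-2(3H)-one (carbinol carbon as a mixture of epimers), via lithiated dithiane 14 (not isolated), via lithium enolate 15 (not isolated)
Conditions: n-BuLi, THF, −78 °C; then 13, −78 °C; then 12, −78 °C; AcOH quench at −78 °C
Reagents that add atoms: none
Why: n-BuLi removes the dithiane proton of 11 (the most acidic C–H, flanked by two sulfur atoms and the aryl ring); the soft, hindered carbanion 14 adds in conjugate fashion to the β-carbon of 13 on the face opposite the menthyloxy group, and the resulting lithium enolate 15 adds to aldehyde 12 through a closed lithium-bridged six-membered transition state on the face anti to the new β-substituent. The closest known reaction type is the tandem conjugate addition–aldol reaction of lithiated 2-aryl-1,3-dithianes with 5-alkoxy-2(5H)-furanones and aromatic aldehydes, as used for lignan lactones. No ring is closed; the bonds formed are C5–C6 and C1–C2 of the later furofuran. The centre at the lactone β-carbon (furofuran C5) is controlled by the acetal carbon of the auxiliary (anti addition) and that at the α-carbon (furofuran C1) by the bulky β-dithianyl group (trans); the carbinol carbon is not controlled and need not be, because it is ionised in step 14. The step needs 1,4- over 1,2-addition, which the charge-delocalised sulfur-stabilised anion and the unsubstituted β-carbon should secure, and clean capture of the enolate, which a non-enolisable aldehyde at −78 °C and a cold acetic acid quench (no retro-aldol) should secure.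

Step 12
Reactants: 16 (3S,4R,5R)-3-[ArB(hydroxy)methyl]-4-(2-ArC-1,3-dithian-2-yl)-5-(l-menthyloxy)dihydrofuran-2(3H)-one
Product: 17 (3S,4R,5R)-3-[ArB(hydroxy)methyl]-4-(ArC-carbonyl)-5-(l-menthyloxy)dihydrofuran-2(3H)-one
Conditions: Hg(ClO4)2·3H2O, CaCO3, THF/H2O, 0 °C
Reagents that add atoms: water, O
Why: Mercury-assisted hydrolysis of the dithioacetal under CaCO3 buffering unmasks the aryl ketone without touching the silyl ethers, the menthyl acetal, the free carbinol or the aryl iodide.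

Step 13
Reactants: 17 (3S,4R,5R)-3-[ArB(hydroxy)methyl]-4-(ArC-carbonyl)-5-(l-menthyloxy)dihydrofuran-2(3H)-one
Product: 18 (2R,3R)-1-ArB-4-ArC-2,3-bis(hydroxymethyl)butane-1,4-diol (C1 and C4 as mixtures of epimers)
Conditions: LiBH4, THF, 0 °C to rt
Reagents that add atoms: none
Why: Borohydride reduction of the ketone and of the pseudo-ester (hydride opens the lactone to an aldehyde, the freed hemiacetal alkoxide expels menthoxide, and both aldehydes are reduced) gives the tetraol and releases the auxiliary, while LiBH4 leaves the aryl iodide alone and the two new carbinol configurations do not matter.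

Step 14
Reactants: 18 (2R,3R)-1-ArB-4-ArC-2,3-bis(hydroxymethyl)butane-1,4-diol
Product: 20 (1R,2S,5R,6S)-2-ArB-6-ArC-3,7-dioxabicyclo[3.3.0]octane, via mono-tetrahydrofuran diol 19 (not isolated)
Conditions: BF3·OEt2 (cat.), 4 Å MS, CH2Cl2, −40 to 0 °C
Reagents that add atoms: none
Why: Acid-catalysed double cyclodehydration (SN1 etherification), in which each electron-rich benzylic alcohol ionises (the ring C carbinol probably first) and its cation is captured 5-exo by the hydroxymethyl oxygen on the neighbouring carbon so that each aryl group ends on the convex face (C2 and C6 exo) whatever the carbinol configuration, with catalytic acid and low temperature keeping the closure kinetic and sparing the cis-dihydrobenzofuran and the silyl ethers.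

Step 15
Reactants: 21 4-bromo-2-methoxyphenol
Product: 22 (4-bromo-2-methoxyphenoxy)(tert-butyl)dimethylsilane
Conditions: TBSCl, imidazole, DMF, rt
Reagents that add atoms: tert-butyldimethylsilyl chloride, CC(C)(C)[Si](C)(C)Cl
Why: O-silylation of the phenol allows the bromine–lithium exchange of the next step.

Step 16
Reactants: 22 (4-bromo-2-methoxyphenoxy)(tert-butyl)dimethylsilane; 23 3-(TBSO)propanal
Product: 25 1-[4-(TBSO)-3-methoxyphenyl]-3-(TBSO)propan-1-ol (racemic), via aryllithium 24 (not isolated)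
Conditions: n-BuLi, THF, −78 °C; then 23, −78 °C; aq. work-up
Reagents that add atoms: none
Why: Bromine–lithium exchange followed by 1,2-addition of the aryllithium to the aldehyde, the lithium sitting para to the silyloxy group so that no silyl shift can occur.

Step 17
Reactants: 25 1-[4-(TBSO)-3-methoxyphenyl]-3-(TBSO)propan-1-ol
Product: 26 1-[4-(TBSO)-3-methoxyphenyl]-3-(TBSO)propan-1-one
Conditions: Dess–Martin periodinane, CH2Cl2, rt
Reagents that add atoms: none
Why: Dess–Martin oxidation of the secondary benzylic alcohol to the aryl ketone under near-neutral conditions that should not eliminate the β-silyloxy group.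

Step 18
Reactants: 26 1-[4-(TBSO)-3-methoxyphenyl]-3-(TBSO)propan-1-one
Product: 28 2-bromo-1-[4-(TBSO)-3-methoxyphenyl]-3-(TBSO)propan-1-one (racemic), via trimethylsilyl enol ether 27 (not isolated)
Conditions: TMSOTf, Et3N, CH2Cl2, 0 °C; then NBS, THF, −78 °C
Reagents that add atoms: N-bromosuccinimide, O=C1CCC(=O)N1Br
Why: Soft enolisation to the silyl enol ether and electrophilic α-bromination with NBS, which avoids a metal enolate that could expel the β-silyloxy group and reacts much faster than the acyl-deactivated arene.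

Step 19
Reactants: 20 (1R,2S,5R,6S)-2-ArB-6-ArC-3,7-dioxabicyclo[3.3.0]octane; 28 2-bromo-1-[4-(TBSO)-3-methoxyphenyl]-3-(TBSO)propan-1-one
Product: 30 (2S)-1-[4-(TBSO)-3-methoxyphenyl]-3-(TBSO)-2-{2-(TBSO)-3-methoxy-5-[(1R,2S,5R,6S)-6-ArC-3,7-dioxabicyclo[3.3.0]oct-2-yl]phenyl}propan-1-one, via arylzinc iodide 29 (not isolated)
Conditions: Zn dust, LiCl, THF, 50 °C; then 28, NiCl2·glyme (cat.), chiral pybox ligand (cat.), glyme/THF, −30 °C
Reagents that add atoms: none
Why: Enantioconvergent Negishi α-arylation of a racemic secondary α-bromo ketone, in which nickel turns both enantiomers of 28 into a common α-keto radical and the chiral pybox ligand decides the configuration of the new C–aryl bond (S) at −30 °C without base so that the enolisable centre is kept, the arylzinc being made by LiCl-promoted zinc insertion to avoid an ortho-lithiated aryl silyl ether and its O-to-C silyl shift.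

Step 20
Reactants: 30 (2S)-1-[4-(TBSO)-3-methoxyphenyl]-3-(TBSO)-2-{2-(TBSO)-3-methoxy-5-[(1R,2S,5R,6S)-6-ArC-3,7-dioxabicyclo[3.3.0]oct-2-yl]phenyl}propan-1-one
Product: 31 CNP0174045.1, (2S)-3-hydroxy-1-(4-hydroxy-3-methoxyphenyl)-2-{2-hydroxy-3-methoxy-5-[(1R,2S,5R,6S)-6-[(2S,3S)-cis-2-(4-hydroxy-3-methoxyphenyl)-3-(hydroxymethyl)-7-methoxy-2,3-dihydrobenzofuran-5-yl]-3,7-dioxabicyclo[3.3.0]oct-2-yl]phenyl}propan-1-one
Conditions: HF·pyridine, pyridine, THF, 0 °C to rt
Reagents that add atoms: none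
Why: Fluoride desilylation with pyridine-buffered HF removes all five silyl ethers under weakly acidic conditions that should neither enolise the α-aryl β-hydroxy ketone nor ionise the benzylic ethers.

## Compound list

1 | vanillin | COc1cc(C=O)ccc1O | starting material
2 | 4-(TBSO)-3-methoxybenzaldehyde | COc1cc(C=O)ccc1O[Si](C)(C)C(C)(C)C | intermediate
3 | [4-(TBSO)-3-methoxyphenyl]methanol | COc1cc(CO)ccc1O[Si](C)(C)C(C)(C)C | intermediate
4 | 5-iodovanillin | COc1cc(C=O)cc(I)c1O | starting material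
5 | 4-{[4-(TBSO)-3-methoxybenzyl]oxy}-3-iodo-5-methoxybenzaldehyde | COc1cc(C=O)cc(I)c1OCc1ccc(O[Si](C)(C)C(C)(C)C)c(OC)c1 | intermediate
6 | 1,3-dioxolane of 5 | COc1cc(C2OCCO2)cc(I)c1OCc1ccc(O[Si](C)(C)C(C)(C)C)c(OC)c1 | intermediate
7 | ethyl aryldiazoacetate | CCOC(=O)C(=[N+]=[N-])c1cc(C2OCCO2)cc(OC)c1OCc1ccc(O[Si](C)(C)C(C)(C)C)c(OC)c1 | intermediate
8 | ethyl (2S,3R)-cis-dihydrobenzofuran-3-carboxylate | O1CCOC1c1cc(OC)c2c(c1)[C@@H](C(=O)OCC)[C@@H](c1ccc(O[Si](C)(C)C(C)(C)C)c(OC)c1)O2 | intermediate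
9 | (2S,3S)-cis-3-(hydroxymethyl)dihydrobenzofuran dioxolane | O1CCOC1c1cc(OC)c2c(c1)[C@@H](CO)[C@@H](c1ccc(O[Si](C)(C)C(C)(C)C)c(OC)c1)O2 | intermediate
10 | 2-ArC-1,3-dioxolane | O1CCOC1c1cc(OC)c2c(c1)[C@@H](CO[Si](C)(C)C(C)(C)C)[C@@H](c1ccc(O[Si](C)(C)C(C)(C)C)c(OC)c1)O2 | intermediate
11 | 2-ArC-1,3-dithiane | C1(SCCCS1)c1cc(OC)c2c(c1)[C@@H](CO[Si](C)(C)C(C)(C)C)[C@@H](c1ccc(O[Si](C)(C)C(C)(C)C)c(OC)c1)O2 | intermediate
12 | 4-(TBSO)-3-iodo-5-methoxybenzaldehyde | COc1cc(C=O)cc(I)c1O[Si](C)(C)C(C)(C)C | intermediate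
13 | (5R)-5-(l-menthyloxy)-2(5H)-furanone | O=C1O[C@@H](O[C@@H]2C[C@H](C)CC[C@H]2C(C)C)C=C1 | starting material
14 | 2-lithio derivative of 11 | [Li]C1(SCCCS1)c1cc(OC)c2c(c1)[C@@H](CO[Si](C)(C)C(C)(C)C)[C@@H](c1ccc(O[Si](C)(C)C(C)(C)C)c(OC)c1)O2 | intermediate (not isolated)
15 | lithium enolate of the 4,5-trans conjugate adduct | [Li]OC1O[C@@H](O[C@@H]2C[C@H](C)CC[C@H]2C(C)C)[C@H](C2(SCCCS2)c2cc(OC)c3c(c2)[C@@H](CO[Si](C)(C)C(C)(C)C)[C@@H](c2ccc(O[Si](C)(C)C(C)(C)C)c(OC)c2)O3)C=1 | intermediate (not isolated)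
16 | (3S,4R,5R) aldol–dithiane lactone, carbinol carbon undefined | O=C1O[C@@H](O[C@@H]2C[C@H](C)CC[C@H]2C(C)C)[C@H](C2(SCCCS2)c2cc(OC)c3c(c2)[C@@H](CO[Si](C)(C)C(C)(C)C)[C@@H](c2ccc(O[Si](C)(C)C(C)(C)C)c(OC)c2)O3)[C@H]1C(O)c1cc(OC)c(O[Si](C)(C)C(C)(C)C)c(I)c1 | intermediate
17 | (3S,4R,5R) keto lactone, carbinol carbon undefined | O=C1O[C@@H](O[C@@H]2C[C@H](C)CC[C@H]2C(C)C)[C@H](C(=O)c2cc(OC)c3c(c2)[C@@H](CO[Si](C)(C)C(C)(C)C)[C@@H](c2ccc(O[Si](C)(C)C(C)(C)C)c(OC)c2)O3)[C@H]1C(O)c1cc(OC)c(O[Si](C)(C)C(C)(C)C)c(I)c1 | intermediate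
18 | (2R,3R) tetraol, both carbinol carbons undefined | OC[C@H](C(O)c1cc(OC)c2c(c1)[C@@H](CO[Si](C)(C)C(C)(C)C)[C@@H](c1ccc(O[Si](C)(C)C(C)(C)C)c(OC)c1)O2)[C@H](CO)C(O)c1cc(OC)c(O[Si](C)(C)C(C)(C)C)c(I)c1 | intermediate
19 | [(3R,4R,5S)-5-ArC-4-(hydroxymethyl)tetrahydrofuran-3-yl](ArB)methanol | OC(c1cc(OC)c(O[Si](C)(C)C(C)(C)C)c(I)c1)[C@H]1CO[C@H](c2cc(OC)c3c(c2)[C@@H](CO[Si](C)(C)C(C)(C)C)[C@@H](c2ccc(O[Si](C)(C)C(C)(C)C)c(OC)c2)O3)[C@H]1CO | intermediate (not isolated)
20 | (1R,2S,5R,6S)-2-ArB-6-ArC-3,7-dioxabicyclo[3.3.0]octane | Ic1cc([C@H]2OC[C@H]3[C@@H]2CO[C@@H]3c2cc(OC)c3c(c2)[C@@H](CO[Si](C)(C)C(C)(C)C)[C@@H](c2ccc(O[Si](C)(C)C(C)(C)C)c(OC)c2)O3)cc(OC)c1O[Si](C)(C)C(C)(C)C | intermediate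
21 | 4-bromo-2-methoxyphenol | COc1cc(Br)ccc1O | starting material
22 | (4-bromo-2-methoxyphenoxy)(tert-butyl)dimethylsilane | COc1cc(Br)ccc1O[Si](C)(C)C(C)(C)C | intermediate
23 | 3-(TBSO)propanal | O=CCCO[Si](C)(C)C(C)(C)C | starting material
24 | 4-(TBSO)-3-methoxyphenyllithium | [Li]c1ccc(O[Si](C)(C)C(C)(C)C)c(OC)c1 | intermediate (not isolated)
25 | 1-[4-(TBSO)-3-methoxyphenyl]-3-(TBSO)propan-1-ol (racemic) | COc1cc(C(O)CCO[Si](C)(C)C(C)(C)C)ccc1O[Si](C)(C)C(C)(C)C | intermediate
26 | 1-[4-(TBSO)-3-methoxyphenyl]-3-(TBSO)propan-1-one | COc1cc(C(=O)CCO[Si](C)(C)C(C)(C)C)ccc1O[Si](C)(C)C(C)(C)C | intermediate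
27 | (Z)-trimethylsilyl enol ether of 26 | COc1cc(/C(O[Si](C)(C)C)=C/CO[Si](C)(C)C(C)(C)C)ccc1O[Si](C)(C)C(C)(C)C | intermediate (not isolated)
28 | 2-bromo-1-[4-(TBSO)-3-methoxyphenyl]-3-(TBSO)propan-1-one (racemic) | COc1cc(C(=O)C(Br)CO[Si](C)(C)C(C)(C)C)ccc1O[Si](C)(C)C(C)(C)C | intermediate
29 | arylzinc iodide from 20 | I[Zn]c1cc([C@H]2OC[C@H]3[C@@H]2CO[C@@H]3c2cc(OC)c3c(c2)[C@@H](CO[Si](C)(C)C(C)(C)C)[C@@H](c2ccc(O[Si](C)(C)C(C)(C)C)c(OC)c2)O3)cc(OC)c1O[Si](C)(C)C(C)(C)C | intermediate (not isolated)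
30 | penta-TBS ether of the target, (S) at the ketone α-carbon | COc1cc(C(=O)[C@H](CO[Si](C)(C)C(C)(C)C)c2cc([C@H]3OC[C@H]4[C@@H]3CO[C@@H]4c3cc(OC)c4c(c3)[C@@H](CO[Si](C)(C)C(C)(C)C)[C@@H](c3ccc(O[Si](C)(C)C(C)(C)C)c(OC)c3)O4)cc(OC)c2O[Si](C)(C)C(C)(C)C)ccc1O[Si](C)(C)C(C)(C)C | intermediate
31 | CNP0174045.1 | COc1cc(C(=O)[C@H](CO)c2cc([C@H]3OC[C@H]4[C@@H]3CO[C@@H]4c3cc(OC)c4c(c3)[C@@H](CO)[C@@H](c3ccc(O)c(OC)c3)O4)cc(OC)c2O)ccc1O | target

## Step count and risks

Total: 20 steps. Longest linear sequence: 15 steps (1–9, 11–14, 19, 20).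

Step 19. What may go wrong: slow transfer of the hindered ortho-silyloxy aryl group from zinc to nickel, loss of silyloxide from the β-position of the nickel enolate, or enolisation of the product during the coupling. The fallback sets out from 20 and builds the arm in the other order. Palladium-catalysed ketone α-arylation (Pd2(dba)3, Xantphos, K3PO4, toluene, 80 °C) with 1-[4-(TBSO)-3-methoxyphenyl]ethanone F1 (from acetovanillone and TBSCl) gives the deoxybenzoin F2. Soft enolisation (TMSOTf, Et3N) gives the Z trimethylsilyl enol ether F3. Catalytic enantioselective hydroxymethylation with aqueous formaldehyde (Sc(OTf)3, chiral 2,2'-bipyridine diol ligand, DME/H2O, −20 °C) gives the (S)-hydroxymethyl ketone F4. Its four silyl ethers are removed under the conditions of step 20, which returns to the route at 31.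

Step 14. What may go wrong: the acid also ionises the benzylic C2–O bond of the cis-dihydrobenzofuran (epimerisation to trans), cleaves the primary silyl ether, lets a benzylic hydroxyl instead of a hydroxymethyl group capture the cation (2,5-diaryltetrahydrofuran), or equilibrates an aryl group to the endo position. The fallback sets out from 18 and ionises under basic conditions. TESCl (2 equiv) and imidazole in CH2Cl2 at −40 °C silylate the two primary hydroxyls to give the bis(triethylsilyl) ether F5. MsCl and Et3N in CH2Cl2 at −20 to 0 °C convert both benzylic hydroxyls into the bis-mesylate F6, which ionises in the flask. Each benzylic cation is captured by the neighbouring silyl ether oxygen with loss of the triethylsilyl group, which returns to the route at 20.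

Step 11. What may go wrong: the enolate is not captured cleanly (proton transfer, reversal of the aldol addition during work-up), or the bulky anion adds partly 1,2. The fallback sets out from 11 and 13 and separates the two bond formations. Anion 14 is added to 13 and the enolate is protonated at −78 °C to give the trans Michael adduct (4R,5R)-4-(2-ArC-1,3-dithian-2-yl)-5-(l-menthyloxy)dihydrofuran-2(3H)-one F7. Deprotonation with LiN(i-Pr)2 at −78 °C, exchange of lithium for zinc with ZnCl2 and addition of 12 then give the less reversible zinc aldol reaction, which returns to the route at 16.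

## Further compounds

F1 | step 19 | 1-[4-(TBSO)-3-methoxyphenyl]ethanone | COc1cc(C(C)=O)ccc1O[Si](C)(C)C(C)(C)C
F2 | step 19 | deoxybenzoin, 1-[4-(TBSO)-3-methoxyphenyl]-2-{2-(TBSO)-3-methoxy-5-[(1R,2S,5R,6S)-6-ArC-3,7-dioxabicyclo[3.3.0]oct-2-yl]phenyl}ethanone | COc1cc(C(=O)Cc2cc([C@H]3OC[C@H]4[C@@H]3CO[C@@H]4c3cc(OC)c4c(c3)[C@@H](CO[Si](C)(C)C(C)(C)C)[C@@H](c3ccc(O[Si](C)(C)C(C)(C)C)c(OC)c3)O4)cc(OC)c2O[Si](C)(C)C(C)(C)C)ccc1O[Si](C)(C)C(C)(C)C
F3 | step 19 | (Z)-trimethylsilyl enol ether of F2 | COc1cc(/C(O[Si](C)(C)C)=C/c2cc([C@H]3OC[C@H]4[C@@H]3CO[C@@H]4c3cc(OC)c4c(c3)[C@@H](CO[Si](C)(C)C(C)(C)C)[C@@H](c3ccc(O[Si](C)(C)C(C)(C)C)c(OC)c3)O4)cc(OC)c2O[Si](C)(C)C(C)(C)C)ccc1O[Si](C)(C)C(C)(C)C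
F4 | step 19 | (2S)-3-hydroxy ketone with four TBS ethers | COc1cc(C(=O)[C@H](CO)c2cc([C@H]3OC[C@H]4[C@@H]3CO[C@@H]4c3cc(OC)c4c(c3)[C@@H](CO[Si](C)(C)C(C)(C)C)[C@@H](c3ccc(O[Si](C)(C)C(C)(C)C)c(OC)c3)O4)cc(OC)c2O[Si](C)(C)C(C)(C)C)ccc1O[Si](C)(C)C(C)(C)C
F5 | step 14 | bis(triethylsilyl) ether of 18 at the two primary hydroxyls | CC[Si](CC)(CC)OC[C@H](C(O)c1cc(OC)c2c(c1)[C@@H](CO[Si](C)(C)C(C)(C)C)[C@@H](c1ccc(O[Si](C)(C)C(C)(C)C)c(OC)c1)O2)[C@H](CO[Si](CC)(CC)CC)C(O)c1cc(OC)c(O[Si](C)(C)C(C)(C)C)c(I)c1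
F6 | step 14 | bis(benzylic mesylate) of F5 | CC[Si](CC)(CC)OC[C@H](C(OS(C)(=O)=O)c1cc(OC)c2c(c1)[C@@H](CO[Si](C)(C)C(C)(C)C)[C@@H](c1ccc(O[Si](C)(C)C(C)(C)C)c(OC)c1)O2)[C@H](CO[Si](CC)(CC)CC)C(OS(C)(=O)=O)c1cc(OC)c(O[Si](C)(C)C(C)(C)C)c(I)c1
F7 | step 11 | (4R,5R)-4-(2-ArC-1,3-dithian-2-yl)-5-(l-menthyloxy)dihydrofuran-2(3H)-one | O=C1O[C@@H](O[C@@H]2C[C@H](C)CC[C@H]2C(C)C)[C@H](C2(SCCCS2)c2cc(OC)c3c(c2)[C@@H](CO[Si](C)(C)C(C)(C)C)[C@@H](c2ccc(O[Si](C)(C)C(C)(C)C)c(OC)c2)O3)C1
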